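**Retrosynthetic overview**
1. Target 30 ⇒ iodo-enal 29: the ten-membered ring is closed last, at C2–C3, by an intramolecular Nozaki–Hiyama–Kishi coupling (sets C3).
2. 29 ⇒ lactone 23 by desilylation, angeloylation of C8–OH, and unmasking/oxidation of C3.
3. 23 ⇒ bromide 15 + enal 21: key C6–C7 bond by intermolecular indium-mediated carbonyl allylation, then lactonisation; the cis-fused α-methylene-γ-butyrolactone is the first ring (sets C6, C7).
4. 15 ⇒ (R)-linalool (C10), L-proline α-aminoxylation (C8), Takai iodo-olefination (1E), Baylis–Hillman reaction with methyl acrylate (C11–C13).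
5. 21 ⇒ propargyl alcohol via syn-carbocupration of a butynoate (4Z).

Assumption: positions are given in germacrane numbering (C6 lactone carbinol, C7, C8 ester carbinol, C10 tertiary carbinol, C3 allylic carbinol, C11=C13 methylene, C12 lactone carbonyl); commercial (R)-(−)-linalool of high ee is used.

**Route**

Step 1
Reactants: 1 (R)-(−)-linalool
Product: 2 (3R)-3,7-dimethyl-3-[(triethylsilyl)oxy]octa-1,6-diene
Conditions: Et3SiOTf, 2,6-lutidine, CH2Cl2, −78 to 0 °C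
Reagents that add atoms: triethylsilyl trifluoromethanesulfonate, CC[Si](CC)(CC)OS(=O)(=O)C(F)(F)F
Why: Silylation of the tertiary alcohol with a silyl triflate masks C10–OH so that the later aldehydes cannot close to lactols; the C10 stereocentre comes unchanged from linalool.

Step 2
Reactants: 2 (3R)-3,7-dimethyl-3-[(triethylsilyl)oxy]octa-1,6-diene
Product: 4 (4R)-4-methyl-4-[(triethylsilyl)oxy]hex-5-enal, via ozonide 3 (not isolated)
Conditions: O3, CH2Cl2, −78 °C, Sudan Red 7B as end-point indicator; then PPh3, −78 °C to rt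
Reagents that add atoms: ozone, [O-][O+]=O
Why: Chemoselective ozonolysis, because the electron-rich trisubstituted alkene reacts far faster than the vinyl group on the silyloxy-substituted quaternary carbon.

Step 3
Reactants: 4 (4R)-4-methyl-4-[(triethylsilyl)oxy]hex-5-enal
Product: 6 (2R,4R)-4-methyl-2-[(phenylamino)oxy]-4-[(triethylsilyl)oxy]hex-5-en-1-ol, via aminoxy aldehyde 5 (not isolated)
Conditions: PhNO (1.0 equiv), L-proline (0.3 equiv), DMSO, rt, 30 min; then NaBH4, EtOH, 0 °C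
Reagents that add atoms: nitrosobenzene, O=Nc1ccccc1
Why: Proline-catalysed α-aminoxylation: the L-proline enamine is oxygenated by PhNO on one face under catalyst control to give the (R)-α-oxy aldehyde (sets C8), which is reduced at once to prevent epimerisation.

Step 4
Reactants: 6 (2R,4R)-4-methyl-2-[(phenylamino)oxy]-4-[(triethylsilyl)oxy]hex-5-en-1-ol
Product: 7 (2R,4R)-4-methyl-4-[(triethylsilyl)oxy]hex-5-ene-1,2-diol
Conditions: Zn dust, AcOH/EtOH 1:3, rt, 1 h
Reagents that add atoms: none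
Why: Reductive cleavage of the weak N–O bond by zinc in acetic acid frees the 1,2-diol without touching the alkene, the hindered tertiary silyl ether or C8.

Step 5
Reactants: 7 (2R,4R)-4-methyl-4-[(triethylsilyl)oxy]hex-5-ene-1,2-diol
Product: 8 (3R,5R)-3-methyl-3,5,6-tris[(triethylsilyl)oxy]hex-1-ene
Conditions: Et3SiCl, imidazole, DMAP (cat.), CH2Cl2, 0 °C to rt
Reagents that add atoms: chlorotriethylsilane, CC[Si](Cl)(CC)CC
Why: Standard silylation of the primary and secondary hydroxyls; the primary silyl ether is the latent C7 aldehyde.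

Step 6
Reactants: 8 (3R,5R)-3-methyl-3,5,6-tris[(triethylsilyl)oxy]hex-1-ene
Product: 10 (2R,4R)-2-methyl-2,4,5-tris[(triethylsilyl)oxy]pentanal, via ozonide 9 (not isolated)
Conditions: O3, CH2Cl2, −78 °C; then PPh3, −78 °C to rt
Reagents that add atoms: ozone, [O-][O+]=O
Why: Ozonolysis of the only remaining alkene gives the C1 aldehyde, which is non-epimerisable because its α-carbon (C10) is quaternary.

Step 7
Reactants: 10 (2R,4R)-2-methyl-2,4,5-tris[(triethylsilyl)oxy]pentanal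
Product: 11 (1E,3R,5R)-1-iodo-3-methyl-3,5,6-tris[(triethylsilyl)oxy]hex-1-ene
Conditions: CrCl2 (6 equiv), CHI3 (2 equiv), THF, 0 °C to rt, dark
Reagents that add atoms: iodoform, IC(I)I
Why: Takai olefination: the geminal dichromium reagent adds to the aldehyde and eliminates to the (E)-iodoalkene, E being strongly favoured with a bulky α-quaternary aldehyde (sets the 1E geometry).

Step 8
Reactants: 11 (1E,3R,5R)-1-iodo-3-methyl-3,5,6-tris[(triethylsilyl)oxy]hex-1-ene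
Product: 12 (2R,4R,5E)-6-iodo-4-methyl-2,4-bis[(triethylsilyl)oxy]hex-5-enal
Conditions: (COCl)2, DMSO, CH2Cl2, −78 to −40 °C; then Et3N, to 0 °C
Reagents that add atoms: none
Why: Under Swern conditions the chlorosulfonium ion attacks only the unhindered primary triethylsilyl ether and oxidises it directly to the aldehyde, leaving the secondary and tertiary silyl ethers and C8 untouched at low temperature.

Step 9
Reactants: 12 (2R,4R,5E)-6-iodo-4-methyl-2,4-bis[(triethylsilyl)oxy]hex-5-enal, 13 methyl acrylate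
Product: 14 methyl (4R,6R,7E)-3-hydroxy-8-iodo-6-methyl-2-methylidene-4,6-bis[(triethylsilyl)oxy]oct-7-enoate (both C3 epimers)
Conditions: DABCO (1 equiv), methyl acrylate (10 equiv), MeOH (2 equiv), rt, 3–5 d
Reagents that add atoms: none
Why: Morita–Baylis–Hillman reaction of the inductively activated α-silyloxy aldehyde; the new carbinol centre becomes sp2 in the next step, so the epimer mixture is used as such.

Step 10
Reactants: 14 methyl (4R,6R,7E)-3-hydroxy-8-iodo-6-methyl-2-methylidene-4,6-bis[(triethylsilyl)oxy]oct-7-enoate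
Product: 15 methyl (2Z,4R,6R,7E)-2-(bromomethyl)-8-iodo-6-methyl-4,6-bis[(triethylsilyl)oxy]octa-2,7-dienoate
Conditions: NBS, Me2S, CH2Cl2, −20 °C to rt
Reagents that add atoms: N-bromosuccinimide, BrN1C(=O)CCC1=O
Why: Corey–Kim-type activation of the allylic alcohol followed by SN2′ return of bromide gives the conjugated, thermodynamically preferred (2Z)-2-(bromomethyl)alkenoate under neutral conditions.

Step 11
Reactants: 16 prop-2-yn-1-ol
Product: 17 1-methoxy-4-[(prop-2-yn-1-yloxy)methyl]benzene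
Conditions: NaH, THF, 0 °C; then 4-methoxybenzyl chloride, Bu4NI (cat.), rt
Reagents that add atoms: 4-methoxybenzyl chloride, COc1ccc(CCl)cc1
Why: Williamson etherification; NaH removes only the hydroxyl proton, not the far less acidic alkyne proton.

Step 12
Reactants: 17 1-methoxy-4-[(prop-2-yn-1-yloxy)methyl]benzene
Product: 18 methyl 4-[(4-methoxybenzyl)oxy]but-2-ynoate
Conditions: n-BuLi, THF, −78 °C; then ClCO2Me, −78 to 0 °C
Reagents that add atoms: methyl chloroformate, COC(Cl)=O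
Why: Acylation of the lithium acetylide with a chloroformate gives the ynoate.

Step 13
Reactants: 18 methyl 4-[(4-methoxybenzyl)oxy]but-2-ynoate
Product: 19 methyl (2Z)-4-[(4-methoxybenzyl)oxy]-3-methylbut-2-enoate
Conditions: Me2CuLi (from CuI and 2 MeLi), THF, −78 °C, 1 h; quench at −78 °C with sat. aq NH4Cl
Reagents that add atoms: lithium dimethylcuprate, [Li+].C[Cu-]C
Why: Gilman cuprate addition to the ynoate is a syn carbocupration at −78 °C, so cold protonation leaves the ester and the CH2O group cis, which fixes the 4Z olefin of the target.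

Step 14
Reactants: 19 methyl (2Z)-4-[(4-methoxybenzyl)oxy]-3-methylbut-2-enoate
Product: 20 (2Z)-4-[(4-methoxybenzyl)oxy]-3-methylbut-2-en-1-ol
Conditions: i-Bu2AlH (2.5 equiv), CH2Cl2, −78 °C; aq. potassium sodium tartrate work-up
Reagents that add atoms: none
Why: 1,2-Reduction of the enoate by the aluminium hydride gives the allylic alcohol with the olefin geometry retained.

Step 15
Reactants: 20 (2Z)-4-[(4-methoxybenzyl)oxy]-3-methylbut-2-en-1-ol
Product: 21 (2Z)-4-[(4-methoxybenzyl)oxy]-3-methylbut-2-enal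
Conditions: MnO2 (20 equiv), CH2Cl2, rt, dark; used at once
Reagents that add atoms: none
Why: Neutral allylic oxidation with MnO2 gives the (Z)-enal without acid or base that would isomerise it to E.

Step 16
Reactants: 15 methyl (2Z,4R,6R,7E)-2-(bromomethyl)-8-iodo-6-methyl-4,6-bis[(triethylsilyl)oxy]octa-2,7-dienoate, 21 (2Z)-4-[(4-methoxybenzyl)oxy]-3-methylbut-2-enal
Product: 23 (4S,5S)-4-[(1R,3R,4E)-5-iodo-3-methyl-1,3-bis(triethylsilyloxy)pent-4-en-1-yl]-5-[(1Z)-3-[(4-methoxybenzyl)oxy]-2-methylprop-1-en-1-yl]-3-methylidenedihydrofuran-2(3H)-one, via hydroxy ester 22 (not isolated)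
Conditions: In powder (2 equiv), THF/H2O 3:1, rt, 12 h; then crude, PPTS (0.2 equiv), 4 Å molecular sieves, CH2Cl2, rt
Reagents that add atoms: none
Why: Indium-mediated Barbier carbonyl allylation then lactonisation: the (Z)-allylindium adds 1,2 to the enal at its γ-carbon C7 through a chair transition state to give the 6,7-syn adduct and hence the cis-lactone, and the aldehyde is expected to approach C7 anti to the C9 chain with C8–H eclipsing the allyl unit (allylic 1,3-strain) and the silyloxy group outside, which gives the C6 and C7 configurations of the target from 8R.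

Step 17
Reactants: 23 (4S,5S)-4-[(1R,3R,4E)-5-iodo-3-methyl-1,3-bis(triethylsilyloxy)pent-4-en-1-yl]-5-[(1Z)-3-[(4-methoxybenzyl)oxy]-2-methylprop-1-en-1-yl]-3-methylidenedihydrofuran-2(3H)-one
Product: 24 (4R,5S)-4-[(1R,3R,4E)-1,3-dihydroxy-5-iodo-3-methylpent-4-en-1-yl]-5-[(1Z)-3-[(4-methoxybenzyl)oxy]-2-methylprop-1-en-1-yl]-3-methylidenedihydrofuran-2(3H)-one
Conditions: HF·pyridine, pyridine, THF, 0 °C to rt
Reagents that add atoms: none
Why: Buffered fluoride removes both triethylsilyl ethers while the PMB ether, the iodoalkene and the already closed 6,12-lactone stay intact.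

Step 18
Reactants: 24 (4R,5S)-4-[(1R,3R,4E)-1,3-dihydroxy-5-iodo-3-methylpent-4-en-1-yl]-5-[(1Z)-3-[(4-methoxybenzyl)oxy]-2-methylprop-1-en-1-yl]-3-methylidenedihydrofuran-2(3H)-one, 25 angelic acid
Product: 27 (1R,3R,4E)-3-hydroxy-5-iodo-1-[(2S,3R)-2-{(1Z)-3-[(4-methoxybenzyl)oxy]-2-methylprop-1-en-1-yl}-4-methylidene-5-oxooxolan-3-yl]-3-methylpent-4-en-1-yl (2Z)-2-methylbut-2-enoate, via mixed anhydride 26 (not isolated)
Conditions: 25, 2,4,6-trichlorobenzoyl chloride, Et3N, toluene, rt, 2 h; then 24, toluene, 80 °C (no DMAP)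
Reagents that add atoms: none
Why: Yamaguchi esterification acylates the secondary C8–OH selectively over the tertiary C10–OH, and the DMAP-free mixed-anhydride protocol avoids isomerisation of the angelate to the tiglate.

Step 19
Reactants: 27 (1R,3R,4E)-3-hydroxy-5-iodo-1-[(2S,3R)-2-{(1Z)-3-[(4-methoxybenzyl)oxy]-2-methylprop-1-en-1-yl}-4-methylidene-5-oxooxolan-3-yl]-3-methylpent-4-en-1-yl (2Z)-2-methylbut-2-enoate
Product: 28 (1R,3R,4E)-3-hydroxy-1-[(2S,3R)-2-[(1Z)-3-hydroxy-2-methylprop-1-en-1-yl]-4-methylidene-5-oxooxolan-3-yl]-5-iodo-3-methylpent-4-en-1-yl (2Z)-2-methylbut-2-enoate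
Conditions: DDQ (1.5 equiv), CH2Cl2/pH 7 phosphate buffer 10:1, 0 °C
Reagents that add atoms: none
Why: Oxidative cleavage of the electron-rich PMB ether by DDQ under buffered conditions spares the esters, the iodoalkene and the tertiary alcohol.

Step 20
Reactants: 28 (1R,3R,4E)-3-hydroxy-1-[(2S,3R)-2-[(1Z)-3-hydroxy-2-methylprop-1-en-1-yl]-4-methylidene-5-oxooxolan-3-yl]-5-iodo-3-methylpent-4-en-1-yl (2Z)-2-methylbut-2-enoate
Product: 29 (1R,3R,4E)-3-hydroxy-5-iodo-3-methyl-1-[(2S,3R)-4-methylidene-2-[(1Z)-2-methyl-3-oxoprop-1-en-1-yl]-5-oxooxolan-3-yl]pent-4-en-1-yl (2Z)-2-methylbut-2-enoate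
Conditions: MnO2 (20 equiv), CH2Cl2, rt, dark; used at once
Reagents that add atoms: none
Why: MnO2 oxidises only the primary allylic alcohol (the tertiary alcohol is inert) and gives the (Z)-enal under neutral conditions.

Step 21
Reactants: 29 (1R,3R,4E)-3-hydroxy-5-iodo-3-methyl-1-[(2S,3R)-4-methylidene-2-[(1Z)-2-methyl-3-oxoprop-1-en-1-yl]-5-oxooxolan-3-yl]pent-4-en-1-yl (2Z)-2-methylbut-2-enoate
Product: 30 (3aR,4R,6R,7E,9S,10Z,11aS)-6,9-dihydroxy-6,10-dimethyl-3-methylidene-2-oxo-2,3,3a,4,5,6,9,11a-octahydrocyclodeca[b]furan-4-yl (2Z)-2-methylbut-2-enoate (target)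
Conditions: CrCl2 (10 equiv), NiCl2 (0.1 equiv), degassed DMSO, rt, 3 mM, slow addition of 29
Reagents that add atoms: none
Why: Nozaki–Hiyama–Kishi macrocyclisation: the (E)-alkenylchromium formed with retention adds chemoselectively to the aldehyde, and the tether is expected to reach the s-trans (Z)-enal only from the face on which C7 lies when C6–H eclipses the C4=C5 bond (allylic 1,3-strain), which gives the 3S alcohol.

**Compound list**
1 | (R)-(−)-linalool, (3R)-3,7-dimethylocta-1,6-dien-3-ol | C=C[C@](C)(O)CCC=C(C)C | starting material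
2 | (3R)-3,7-dimethyl-3-[(triethylsilyl)oxy]octa-1,6-diene | C=C[C@](C)(O[Si](CC)(CC)CC)CCC=C(C)C | intermediate
3 | 3,3-dimethyl-5-[(3R)-3-methyl-3-(triethylsilyloxy)pent-4-en-1-yl]-1,2,4-trioxolane (ozonide, epimers at the ring CH) | C=C[C@](C)(O[Si](CC)(CC)CC)CCC1OOC(C)(C)O1 | intermediate
4 | (4R)-4-methyl-4-[(triethylsilyl)oxy]hex-5-enal | C=C[C@](C)(O[Si](CC)(CC)CC)CCC=O | intermediate
5 | (2R,4R)-4-methyl-2-[(phenylamino)oxy]-4-[(triethylsilyl)oxy]hex-5-enal | C=C[C@](C)(O[Si](CC)(CC)CC)C[C@@H](ONc1ccccc1)C=O | intermediate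
6 | (2R,4R)-4-methyl-2-[(phenylamino)oxy]-4-[(triethylsilyl)oxy]hex-5-en-1-ol | C=C[C@](C)(O[Si](CC)(CC)CC)C[C@@H](ONc1ccccc1)CO | intermediate
7 | (2R,4R)-4-methyl-4-[(triethylsilyl)oxy]hex-5-ene-1,2-diol | C=C[C@](C)(O[Si](CC)(CC)CC)C[C@@H](O)CO | intermediate
8 | (3R,5R)-3-methyl-3,5,6-tris[(triethylsilyl)oxy]hex-1-ene | C=C[C@](C)(O[Si](CC)(CC)CC)C[C@@H](O[Si](CC)(CC)CC)CO[Si](CC)(CC)CC | intermediate
9 | 3-[(2R,4R)-2,4,5-tris(triethylsilyloxy)pentan-2-yl]-1,2,4-trioxolane (ozonide) | C1(OOCO1)[C@](C)(O[Si](CC)(CC)CC)C[C@@H](O[Si](CC)(CC)CC)CO[Si](CC)(CC)CC | intermediate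
10 | (2R,4R)-2-methyl-2,4,5-tris[(triethylsilyl)oxy]pentanal | O=C[C@](C)(O[Si](CC)(CC)CC)C[C@@H](O[Si](CC)(CC)CC)CO[Si](CC)(CC)CC | intermediate
11 | (1E,3R,5R)-1-iodo-3-methyl-3,5,6-tris[(triethylsilyl)oxy]hex-1-ene | I/C=C/[C@](C)(O[Si](CC)(CC)CC)C[C@@H](O[Si](CC)(CC)CC)CO[Si](CC)(CC)CC | intermediate
12 | (2R,4R,5E)-6-iodo-4-methyl-2,4-bis[(triethylsilyl)oxy]hex-5-enal | I/C=C/[C@](C)(O[Si](CC)(CC)CC)C[C@@H](O[Si](CC)(CC)CC)C=O | intermediate
13 | methyl acrylate | C=CC(=O)OC | starting material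
14 | methyl (4R,6R,7E)-3-hydroxy-8-iodo-6-methyl-2-methylidene-4,6-bis[(triethylsilyl)oxy]oct-7-enoate (both C3 epimers) | I/C=C/[C@](C)(O[Si](CC)(CC)CC)C[C@@H](O[Si](CC)(CC)CC)C(O)C(=C)C(=O)OC | intermediate
15 | methyl (2Z,4R,6R,7E)-2-(bromomethyl)-8-iodo-6-methyl-4,6-bis[(triethylsilyl)oxy]octa-2,7-dienoate | I/C=C/[C@](C)(O[Si](CC)(CC)CC)C[C@@H](O[Si](CC)(CC)CC)/C=C(\CBr)C(=O)OC | intermediate
16 | prop-2-yn-1-ol | C#CCO | starting material
17 | 1-methoxy-4-[(prop-2-yn-1-yloxy)methyl]benzene | C#CCOCc1ccc(OC)cc1 | intermediate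
18 | methyl 4-[(4-methoxybenzyl)oxy]but-2-ynoate | COC(=O)C#CCOCc1ccc(OC)cc1 | intermediate
19 | methyl (2Z)-4-[(4-methoxybenzyl)oxy]-3-methylbut-2-enoate | COC(=O)/C=C(/C)COCc1ccc(OC)cc1 | intermediate
20 | (2Z)-4-[(4-methoxybenzyl)oxy]-3-methylbut-2-en-1-ol | OC/C=C(/C)COCc1ccc(OC)cc1 | intermediate
21 | (2Z)-4-[(4-methoxybenzyl)oxy]-3-methylbut-2-enal | O=C/C=C(/C)COCc1ccc(OC)cc1 | intermediate
22 | methyl (3S,4S,5Z)-4-hydroxy-3-[(1R,3R,4E)-5-iodo-3-methyl-1,3-bis(triethylsilyloxy)pent-4-en-1-yl]-7-[(4-methoxybenzyl)oxy]-6-methyl-2-methylidenehept-5-enoate | COC(=O)C(=C)[C@@H]([C@@H](O)/C=C(/C)COCc1ccc(OC)cc1)[C@H](O[Si](CC)(CC)CC)C[C@@](C)(O[Si](CC)(CC)CC)/C=C/I | intermediate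
23 | (4S,5S)-4-[(1R,3R,4E)-5-iodo-3-methyl-1,3-bis(triethylsilyloxy)pent-4-en-1-yl]-5-[(1Z)-3-[(4-methoxybenzyl)oxy]-2-methylprop-1-en-1-yl]-3-methylidenedihydrofuran-2(3H)-one | C=C1C(=O)O[C@@H](/C=C(/C)COCc2ccc(OC)cc2)[C@H]1[C@H](O[Si](CC)(CC)CC)C[C@@](C)(O[Si](CC)(CC)CC)/C=C/I | intermediate
24 | (4R,5S)-4-[(1R,3R,4E)-1,3-dihydroxy-5-iodo-3-methylpent-4-en-1-yl]-5-[(1Z)-3-[(4-methoxybenzyl)oxy]-2-methylprop-1-en-1-yl]-3-methylidenedihydrofuran-2(3H)-one | C=C1C(=O)O[C@@H](/C=C(/C)COCc2ccc(OC)cc2)[C@H]1[C@H](O)C[C@@](C)(O)/C=C/I | intermediate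
25 | angelic acid, (2Z)-2-methylbut-2-enoic acid | C/C=C(/C)C(=O)O | starting material
26 | (2Z)-2-methylbut-2-enoic 2,4,6-trichlorobenzoic anhydride | C/C=C(/C)C(=O)OC(=O)c1c(Cl)cc(Cl)cc1Cl | intermediate
27 | (1R,3R,4E)-3-hydroxy-5-iodo-1-[(2S,3R)-2-{(1Z)-3-[(4-methoxybenzyl)oxy]-2-methylprop-1-en-1-yl}-4-methylidene-5-oxooxolan-3-yl]-3-methylpent-4-en-1-yl (2Z)-2-methylbut-2-enoate | C=C1C(=O)O[C@@H](/C=C(/C)COCc2ccc(OC)cc2)[C@H]1[C@H](OC(=O)/C(C)=C\C)C[C@@](C)(O)/C=C/I | intermediate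
28 | (1R,3R,4E)-3-hydroxy-1-[(2S,3R)-2-[(1Z)-3-hydroxy-2-methylprop-1-en-1-yl]-4-methylidene-5-oxooxolan-3-yl]-5-iodo-3-methylpent-4-en-1-yl (2Z)-2-methylbut-2-enoate | C=C1C(=O)O[C@@H](/C=C(/C)CO)[C@H]1[C@H](OC(=O)/C(C)=C\C)C[C@@](C)(O)/C=C/I | intermediate
29 | (1R,3R,4E)-3-hydroxy-5-iodo-3-methyl-1-[(2S,3R)-4-methylidene-2-[(1Z)-2-methyl-3-oxoprop-1-en-1-yl]-5-oxooxolan-3-yl]pent-4-en-1-yl (2Z)-2-methylbut-2-enoate | C=C1C(=O)O[C@@H](/C=C(/C)C=O)[C@H]1[C@H](OC(=O)/C(C)=C\C)C[C@@](C)(O)/C=C/I | intermediate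
30 | (3aR,4R,6R,7E,9S,10Z,11aS)-6,9-dihydroxy-6,10-dimethyl-3-methylidene-2-oxo-2,3,3a,4,5,6,9,11a-octahydrocyclodeca[b]furan-4-yl (2Z)-2-methylbut-2-enoate; germacrane descriptors 3S,6S,7R,8R,10R,1E,4Z | C=C1C(=O)O[C@H]2/C=C(/C)[C@@H](O)/C=C/[C@](C)(O)C[C@@H](OC(=O)/C(C)=C\C)[C@@H]12 | target

**Count**
Total: 21 steps. Longest linear sequence: 16 steps (steps 1–10, then 16–21).

**Three steps most likely to fail**

Step 16 (allylation/lactonisation). The syn outcome is well founded, but the face of C7 that is attacked is controlled only by the C8 silyloxy stereocentre, and the opposite sense (aldehyde anti to the silyloxy group) cannot be excluded. The fallback enters with the opposite C8 configuration and inverts it at the acylation. It sets out from 4: D-proline in place of L-proline gives the (2S)-aminoxy aldehyde F1 and, after NaBH4, the aminoxy alcohol F2. The unchanged operations of steps 4–10 lead through the diol F3, the tris-silyl ether F4, the ozonide F5, the aldehyde F6, the iodoalkene F7, the aldehyde F8 and the Baylis–Hillman adduct F9 to the (4S)-bromide F10. Indium-mediated coupling with 21 and lactonisation give the hydroxy ester F11 and the lactone F12, and HF·pyridine gives the (8S)-diol F13. A Mitsunobu esterification of F13 with angelic acid 25 (PPh3, DIAD, toluene, 0 °C) then installs the angelate with inversion at C8 and comes back to the route at 27.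

Step 21 (macrocyclisation). The ten-membered ring is strained, the (Z)-enal can isomerise, and C3 is set only by the conformational argument. The fallback sets out from 29: if the cyclisation gives mainly the C3 epimer F14 (or a mixture), the crude allylic alcohols are oxidised with MnO2 to the cross-conjugated 1(2),4(5)-dien-3-one F15. F15 is reduced under reagent control with (R)-2-methyl-CBS-oxazaborolidine and catecholborane (toluene, −78 °C), the 4-methyl-substituted alkenyl arm acting as the large group, and the route is rejoined at 30.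

Step 9 (Baylis–Hillman reaction). The hindered α-silyloxy aldehyde may react slowly, and days with DABCO risk C8 epimerisation or silyl migration. The fallback sets out from 12 and replaces the amine-catalysed process by a preformed α-metallated acrylate: [1-(methoxycarbonyl)vinyl]diisobutylaluminium, made from methyl propiolate, i-Bu2AlH and N-methylmorpholine N-oxide in THF at 0 °C, adds 1,2 to 12 within hours and gives 14 directly, where the route continues.

**Further compounds**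
F1 | step 16 | (2S,4R)-4-methyl-2-[(phenylamino)oxy]-4-[(triethylsilyl)oxy]hex-5-enal | C=C[C@](C)(O[Si](CC)(CC)CC)C[C@H](ONc1ccccc1)C=O
F2 | step 16 | (2S,4R)-4-methyl-2-[(phenylamino)oxy]-4-[(triethylsilyl)oxy]hex-5-en-1-ol | C=C[C@](C)(O[Si](CC)(CC)CC)C[C@H](ONc1ccccc1)CO
F3 | step 16 | (2S,4R)-4-methyl-4-[(triethylsilyl)oxy]hex-5-ene-1,2-diol | C=C[C@](C)(O[Si](CC)(CC)CC)C[C@H](O)CO
F4 | step 16 | (3R,5S)-3-methyl-3,5,6-tris[(triethylsilyl)oxy]hex-1-ene | C=C[C@](C)(O[Si](CC)(CC)CC)C[C@H](O[Si](CC)(CC)CC)CO[Si](CC)(CC)CC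
F5 | step 16 | 3-[(2R,4S)-2,4,5-tris(triethylsilyloxy)pentan-2-yl]-1,2,4-trioxolane | C1(OOCO1)[C@](C)(O[Si](CC)(CC)CC)C[C@H](O[Si](CC)(CC)CC)CO[Si](CC)(CC)CC
F6 | step 16 | (2R,4S)-2-methyl-2,4,5-tris[(triethylsilyl)oxy]pentanal | O=C[C@](C)(O[Si](CC)(CC)CC)C[C@H](O[Si](CC)(CC)CC)CO[Si](CC)(CC)CC
F7 | step 16 | (1E,3R,5S)-1-iodo-3-methyl-3,5,6-tris[(triethylsilyl)oxy]hex-1-ene | I/C=C/[C@](C)(O[Si](CC)(CC)CC)C[C@H](O[Si](CC)(CC)CC)CO[Si](CC)(CC)CC
F8 | step 16 | (2S,4R,5E)-6-iodo-4-methyl-2,4-bis[(triethylsilyl)oxy]hex-5-enal | I/C=C/[C@](C)(O[Si](CC)(CC)CC)C[C@H](O[Si](CC)(CC)CC)C=O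
F9 | step 16 | methyl (4S,6R,7E)-3-hydroxy-8-iodo-6-methyl-2-methylidene-4,6-bis[(triethylsilyl)oxy]oct-7-enoate (both C3 epimers) | I/C=C/[C@](C)(O[Si](CC)(CC)CC)C[C@H](O[Si](CC)(CC)CC)C(O)C(=C)C(=O)OC
F10 | step 16 | methyl (2Z,4S,6R,7E)-2-(bromomethyl)-8-iodo-6-methyl-4,6-bis[(triethylsilyl)oxy]octa-2,7-dienoate | I/C=C/[C@](C)(O[Si](CC)(CC)CC)C[C@H](O[Si](CC)(CC)CC)/C=C(\CBr)C(=O)OC
F11 | step 16 | methyl (3S,4S,5Z)-4-hydroxy-3-[(1S,3R,4E)-5-iodo-3-methyl-1,3-bis(triethylsilyloxy)pent-4-en-1-yl]-7-[(4-methoxybenzyl)oxy]-6-methyl-2-methylidenehept-5-enoate | COC(=O)C(=C)[C@@H]([C@@H](O)/C=C(/C)COCc1ccc(OC)cc1)[C@@H](O[Si](CC)(CC)CC)C[C@@](C)(O[Si](CC)(CC)CC)/C=C/I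
F12 | step 16 | (4S,5S)-4-[(1S,3R,4E)-5-iodo-3-methyl-1,3-bis(triethylsilyloxy)pent-4-en-1-yl]-5-[(1Z)-3-[(4-methoxybenzyl)oxy]-2-methylprop-1-en-1-yl]-3-methylidenedihydrofuran-2(3H)-one | C=C1C(=O)O[C@@H](/C=C(/C)COCc2ccc(OC)cc2)[C@H]1[C@@H](O[Si](CC)(CC)CC)C[C@@](C)(O[Si](CC)(CC)CC)/C=C/I
F13 | step 16 | (4R,5S)-4-[(1S,3R,4E)-1,3-dihydroxy-5-iodo-3-methylpent-4-en-1-yl]-5-[(1Z)-3-[(4-methoxybenzyl)oxy]-2-methylprop-1-en-1-yl]-3-methylidenedihydrofuran-2(3H)-one | C=C1C(=O)O[C@@H](/C=C(/C)COCc2ccc(OC)cc2)[C@H]1[C@@H](O)C[C@@](C)(O)/C=C/I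
F14 | step 21 | C3 epimer of 30, (3aR,4R,6R,7E,9R,10Z,11aS)-6,9-dihydroxy-6,10-dimethyl-3-methylidene-2-oxo-2,3,3a,4,5,6,9,11a-octahydrocyclodeca[b]furan-4-yl (2Z)-2-methylbut-2-enoate | C=C1C(=O)O[C@H]2/C=C(/C)[C@H](O)/C=C/[C@](C)(O)C[C@@H](OC(=O)/C(C)=C\C)[C@@H]12
F15 | step 21 | (3aR,4R,6R,7E,10Z,11aS)-6-hydroxy-6,10-dimethyl-3-methylidene-2,9-dioxo-2,3,3a,4,5,6,9,11a-octahydrocyclodeca[b]furan-4-yl (2Z)-2-methylbut-2-enoate | C=C1C(=O)O[C@H]2/C=C(/C)C(=O)/C=C/[C@](C)(O)C[C@@H](OC(=O)/C(C)=C\C)[C@@H]12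
F0 | step 9 | none | none
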